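**Strategy.** Everything rests on making the C6–C7 bond last: the CH2–CH2 unit of ring B, the cyclohexane between the norbornane and the bromo-diol ring A, lies between two quaternary carbons (bridgehead C5, methyl-bearing C8), so each end can wait as an alkenyl group. A bridgehead-vinyl norbornene from an enantioselective Diels–Alder reaction is joined to a ring A enone by Mukaiyama–Michael addition (C9–C10) and C8 allylation. In the key step ring-closing metathesis of the C5 vinyl and C8 propenyl groups closes ring B, and hydrogen in the same flask saturates the new alkene and the isopropenyl group. Ring A then receives bromine by radical hydrogenation of a bromoalkene and the diol by hydroxylation and methyl addition.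

Key step: step 13

Locants used below (not IUPAC): C1 = CH–OMe, C2 = norbornane bridgehead CH, C3 = CH2, C4 = CH–isopropyl, C5 = quaternary bridgehead, C6 and C7 = the two CH2 of ring B, C8 = C(CH3), C9 = ring-fusion CH, C10 = norbornane CH bonded to C9, C11 = C(OH)CH3, C12 = CHOH, C13 = CH2, C14 = CHBr, C15 = one-carbon bridge. Ring A = C8, C9, C11–C14. Ring B = C5–C10. Norbornane = C1–C5, C10, C15.

Assumption: the (S)-configured oxazaborolidinium catalyst in step 5 is taken to give the enantiomer drawn for 8; if its facial sense is the opposite, the (R)-catalyst is used and nothing else changes.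

**Step 1**
Reactants: 1 1,4-dioxaspiro[4.5]dec-6-en-8-one
Product: 2 7-iodo-1,4-dioxaspiro[4.5]dec-6-en-8-one
Conditions: I2, pyridine, CH2Cl2, 0 → 23 °C
Reagents that add atoms: iodine, II
Why: Johnson α-iodination of an enone (pyridine conjugate addition, iodination of the enolate, elimination) is standard for cyclohex-2-enones and creates no stereocenter.

**Step 2**
Reactants: 2 7-iodo-1,4-dioxaspiro[4.5]dec-6-en-8-one
Product: 3 7-methyl-1,4-dioxaspiro[4.5]dec-6-en-8-one
Conditions: MeB(OH)2, PdCl2(dppf), K3PO4, dioxane/H2O, 80 °C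
Reagents that add atoms: methylboronic acid, CB(O)O
Why: Suzuki–Miyaura coupling of the α-iodoenone with methylboronic acid should install the α-methyl group; no stereocenter is formed.

**Step 3**
Reactants: 4 3-ethoxycyclopent-2-en-1-one
Product: 5 3-ethenylcyclopent-2-en-1-one
Conditions: CH2=CHMgBr, THF, 0 °C; then 1 M HCl
Reagents that add atoms: vinylmagnesium bromide, C=C[Mg]Br; water, O
Why: Stork–Danheiser sequence, in which 1,2-addition of the Grignard reagent to the vinylogous ester and acid hydrolysis of the enol ether give the transposed 3-substituted enone; no stereocenter.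

**Step 4**
Reactants: 5 3-ethenylcyclopent-2-en-1-one
Product: 6 2-(tert-butyldimethylsilyloxy)-4-ethenylcyclopenta-1,3-diene
Conditions: LDA, THF, −78 °C; TBSOTf; used at once
Reagents that add atoms: tert-butyldimethylsilyl trifluoromethanesulfonate, CC(C)(C)[Si](C)(C)OS(=O)(=O)C(F)(F)F
Why: Kinetic deprotonation at the α' methylene and O-silylation should give the cross-conjugated 2-silyloxy diene, which is used cold to outrun [1,5]-hydrogen shifts; no stereocenter.

**Step 5**
Reactants: 6 2-(tert-butyldimethylsilyloxy)-4-ethenylcyclopenta-1,3-diene; 7 2,2,2-trifluoroethyl acrylate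
Product: 8 2,2,2-trifluoroethyl 5-(tert-butyldimethylsilyloxy)-1-ethenylbicyclo[2.2.1]hept-5-ene-2-endo-carboxylate
Conditions: (S)-o-tolyl oxazaborolidine (from (S)-diphenylprolinol) activated with HNTf2 (10 mol %), CH2Cl2, −78 °C
Reagents that add atoms: none
Why: Catalytic enantioselective Diels–Alder reaction with a chiral oxazaborolidinium Lewis acid, in which the silyloxy group and the substituent on the diene terminus both direct the ester-bearing carbon to the vinyl-substituted terminus (C4–C5 bond), the ester goes endo (C4) and the catalyst fixes the absolute configuration of C2, C4 and C5.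

**Step 6**
Reactants: 8 2,2,2-trifluoroethyl 5-(tert-butyldimethylsilyloxy)-1-ethenylbicyclo[2.2.1]hept-5-ene-2-endo-carboxylate
Product: 9 2-[5-(tert-butyldimethylsilyloxy)-1-ethenylbicyclo[2.2.1]hept-5-en-2-endo-yl]propan-2-ol
Conditions: MeMgBr (3 equiv), THF, −78 → 0 °C; aq. NH4Cl
Reagents that add atoms: methylmagnesium bromide, C[Mg]Br
Why: Double Grignard addition to the activated ester should give the tertiary carbinol without touching the silyl enol ether or the C4 stereocenter.

**Step 7**
Reactants: 9 2-[5-(tert-butyldimethylsilyloxy)-1-ethenylbicyclo[2.2.1]hept-5-en-2-endo-yl]propan-2-ol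
Product: 10 tert-butyl{[4-ethenyl-5-endo-(prop-1-en-2-yl)bicyclo[2.2.1]hept-2-en-2-yl]oxy}dimethylsilane
Conditions: Burgess reagent, toluene, 70 °C
Reagents that add atoms: none
Why: Burgess dehydration (syn elimination through the sulfamate ester) should take one of the six accessible methyl hydrogens rather than the hindered ring hydrogen and so give the isopropenyl group with C4 unchanged.

**Step 8**
Reactants: 10 tert-butyl{[4-ethenyl-5-endo-(prop-1-en-2-yl)bicyclo[2.2.1]hept-2-en-2-yl]oxy}dimethylsilane; 3 7-methyl-1,4-dioxaspiro[4.5]dec-6-en-8-one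
Product: 11 3-exo-[8-(tert-butyldimethylsilyloxy)-7-methyl-1,4-dioxaspiro[4.5]dec-7-en-6-yl]-4-ethenyl-5-endo-(prop-1-en-2-yl)bicyclo[2.2.1]heptan-2-one
Conditions: TBSNTf2 (5 mol %), CH2Cl2, −78 °C
Reagents that add atoms: none
Why: Mukaiyama–Michael addition with silyl transfer, in which the silyl-activated enone is attacked at C9 by the exo face of the norbornene enol ether (the endo face is blocked by the isopropenyl group, which sets C10), an open transition state that keeps the ketal carbon C11 away from bridgehead C5 sets C9, and the silyl group ends on the ring A enolate oxygen so that the C8 enolate is stored regiospecifically.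

**Step 9**
Reactants: 11 3-exo-[8-(tert-butyldimethylsilyloxy)-7-methyl-1,4-dioxaspiro[4.5]dec-7-en-6-yl]-4-ethenyl-5-endo-(prop-1-en-2-yl)bicyclo[2.2.1]heptan-2-one
Product: 12 3-exo-[8-(tert-butyldimethylsilyloxy)-7-methyl-1,4-dioxaspiro[4.5]dec-7-en-6-yl]-4-ethenyl-5-endo-(prop-1-en-2-yl)bicyclo[2.2.1]heptan-2-endo-ol
Conditions: NaBH4, EtOH/THF, −20 °C
Reagents that add atoms: none
Why: Hydride reduction of the norbornanone from the exo face, as with fenchone-type ketones, should give the endo alcohol at C1, trans to the exo substituent on C10.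

**Step 10**
Reactants: 12 3-exo-[8-(tert-butyldimethylsilyloxy)-7-methyl-1,4-dioxaspiro[4.5]dec-7-en-6-yl]-4-ethenyl-5-endo-(prop-1-en-2-yl)bicyclo[2.2.1]heptan-2-endo-ol
Product: 13 tert-butyl{[6-(1-ethenyl-3-endo-methoxy-6-endo-(prop-1-en-2-yl)bicyclo[2.2.1]hept-2-exo-yl)-7-methyl-1,4-dioxaspiro[4.5]dec-7-en-8-yl]oxy}dimethylsilane
Conditions: NaH, MeI, THF/DMF, 0 → 23 °C
Reagents that add atoms: iodomethane, CI
Why: Williamson etherification of the sodium alkoxide; the silyl enol ether and the ketal are stable to NaH and no stereocenter changes.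

**Step 11**
Reactants: 13 tert-butyl{[6-(1-ethenyl-3-endo-methoxy-6-endo-(prop-1-en-2-yl)bicyclo[2.2.1]hept-2-exo-yl)-7-methyl-1,4-dioxaspiro[4.5]dec-7-en-8-yl]oxy}dimethylsilane
Product: 14 6-[1-ethenyl-3-endo-methoxy-6-endo-(prop-1-en-2-yl)bicyclo[2.2.1]hept-2-exo-yl]-7-methyl-7-(prop-2-en-1-yl)-1,4-dioxaspiro[4.5]decan-8-one (allyl trans, methyl cis to the bicycloheptyl group)
Conditions: diallyl carbonate, Pd2(dba)3, PPh3, Bu4N[Ph3SiF2] (0.3 equiv), THF, 30 °C
Reagents that add atoms: diallyl carbonate, C=CCOC(=O)OCC=C
Why: Tsuji allylation of a silyl enol ether (fluoride-initiated), in which the tetrasubstituted enolate is alkylated at C8 regiospecifically and the π-allyl electrophile enters anti to the pseudoaxial bicycloheptyl group on C9, as in conjugate addition–alkylation of 2-methylcyclohexenone, so that allyl is trans and methyl cis to C10.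

**Step 12**
Reactants: 14 6-[1-ethenyl-3-endo-methoxy-6-endo-(prop-1-en-2-yl)bicyclo[2.2.1]hept-2-exo-yl]-7-methyl-7-(prop-2-en-1-yl)-1,4-dioxaspiro[4.5]decan-8-one
Product: 15 6-[1-ethenyl-3-endo-methoxy-6-endo-(prop-1-en-2-yl)bicyclo[2.2.1]hept-2-exo-yl]-7-methyl-7-[(E)-prop-1-en-1-yl]-1,4-dioxaspiro[4.5]decan-8-one
Conditions: RuHCl(CO)(PPh3)3 (5 mol %), toluene, 80 °C
Reagents that add atoms: none
Why: Ruthenium hydride catalysed alkene isomerisation (hydrometalation, β-hydride elimination) should move the terminal double bond into the more stable propenyl position, while the bridgehead vinyl group has no allylic hydrogen and cannot migrate; either alkene geometry serves the next step.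

**Step 13**
Reactants: 15 6-[1-ethenyl-3-endo-methoxy-6-endo-(prop-1-en-2-yl)bicyclo[2.2.1]hept-2-exo-yl]-7-methyl-7-[(E)-prop-1-en-1-yl]-1,4-dioxaspiro[4.5]decan-8-one
Product: 17 saturated tetracyclic keto ketal (C1 endo-OMe; C4 endo-isopropyl; C8 methyl; C11 ethylene ketal; C14 ketone), via ring-B cyclohexene 16 (not isolated)
Conditions: second-generation Grubbs catalyst (H2IMes)(PCy3)Cl2Ru=CHPh (10 mol %), toluene, 80 °C; then H2 (7 atm), 70 °C
Reagents that add atoms: none
Why: Ring-closing olefin metathesis followed in the same flask by hydrogenation on the ruthenium hydride formed from the spent carbene (tandem RCM–hydrogenation, a known one-pot pairing): the ruthenium benzylidene exchanges onto the propenyl group, undergoes [2+2] cycloaddition and cycloreversion with the bridgehead vinyl group and releases propene, which creates the C6=C7 bond. Ring B closes as a cyclohexene by six-membered ring-closing metathesis, the only strain-free closure open to the triene because C7 and C10 are trans-diequatorial on the ring A chair and C9 is exo on the norbornane next to bridgehead C5. No stereocenter is created, and the new ring is necessarily trans-fused to ring A and exo-fused to the norbornane since C5, C8, C9 and C10 are already fixed. The chemoselectivity needed is between three alkenes: the 1,1-disubstituted isopropenyl group could only close a four-membered ring with the C5 vinyl group or a seven-membered trisubstituted alkene with the propenyl group, so it should stay a spectator. Under hydrogen the ruthenium residue should then saturate the cis-disubstituted C6=C7 bond and the isopropenyl group, whose reduction creates no stereocenter because C4 was set in step 5; ketone, ketal and ether are inert.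

**Step 14**
Reactants: 17 saturated tetracyclic keto ketal (C11 ethylene ketal; C14 ketone)
Product: 18 tetracyclic enol triflate (C13=C14–OTf; C11 ethylene ketal)
Conditions: KHMDS, THF, −78 °C; PhNTf2
Reagents that add atoms: N-phenylbis(trifluoromethanesulfonimide), O=S(=O)(N(c1ccccc1)S(=O)(=O)C(F)(F)F)C(F)(F)F
Why: Enol triflate formation, regiospecific because the C14 ketone can only be deprotonated at C13 (C8 is quaternary).

**Step 15**
Reactants: 18 tetracyclic enol triflate (C13=C14–OTf; C11 ethylene ketal)
Product: 19 tetracyclic alkenyl bromide (C13=C14–Br; C11 ethylene ketal)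
Conditions: Ni(cod)2 (10 mol %), LiBr, DMA/THF, 23 °C
Reagents that add atoms: lithium bromide, [Li+].[Br-]
Why: Nickel-catalysed halogen exchange of an alkenyl triflate (oxidative addition, triflate/bromide exchange, reductive elimination) should give the alkenyl bromide without touching the ketal.

**Step 16**
Reactants: 19 tetracyclic alkenyl bromide (C13=C14–Br; C11 ethylene ketal)
Product: 20 tetracyclic bromide (C14 equatorial Br, cis to the C8 methyl group; C11 ethylene ketal)
Conditions: Mn(dpm)3 (cat.), PhSiH3, t-BuOOH, i-PrOH, 22 °C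
Reagents that add atoms: none
Why: Metal hydride hydrogen atom transfer hydrogenation, known to turn haloalkenes into alkyl halides, in which hydrogen atom addition at C13 gives the α-bromo radical at C14 and the second hydrogen arrives on the face opposite the axial C8 methyl group, leaving bromine equatorial (also the thermodynamic isomer).

**Step 17**
Reactants: 20 tetracyclic bromide (C14 equatorial Br; C11 ethylene ketal)
Product: 21 tetracyclic bromo ketone (C11 ketone; C14 equatorial Br)
Conditions: 2 M HCl, THF, 40 °C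
Reagents that add atoms: water, O
Why: Acid-catalysed ketal hydrolysis should unveil the C11 ketone; the secondary bromide and the methyl ether are inert and C9 keeps the more stable trans ring fusion.

**Step 18**
Reactants: 21 tetracyclic bromo ketone (C11 ketone; C14 equatorial Br)
Product: 22 tetracyclic α-hydroxy ketone (C11 ketone; C12 axial OH, trans to the C8 methyl face; C14 equatorial Br)
Conditions: KHMDS, THF, −78 °C; 3-phenyl-2-(phenylsulfonyl)oxaziridine
Reagents that add atoms: 3-phenyl-2-(phenylsulfonyl)oxaziridine (Davis reagent), O=S(=O)(N1OC1c1ccccc1)c1ccccc1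
Why: Kinetic enolate formation at the less hindered C12 methylene and Davis α-hydroxylation, in which oxygen is delivered axially to C12 through a chair-like transition state on the face where only the axial hydrogens on C9 and C14 are met, should give the axial C12 alcohol.

**Step 19**
Reactants: 22 tetracyclic α-hydroxy ketone (C11 ketone; C12 axial OH; C14 equatorial Br)
Product: 23 CNP0130529.1 (target)
Conditions: MeMgBr (5 equiv), THF, −78 → 0 °C; aq. NH4Cl
Reagents that add atoms: methylmagnesium bromide, C[Mg]Br
Why: Grignard addition to the α-hydroxy ketone, in which axial attack on C11 is blocked by the 1,3-diaxial C8 methyl group so that the methyl nucleophile enters equatorially and the tertiary hydroxyl becomes axial, trans-diaxial to the C12 hydroxyl as in the target.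

**Compound list**

1 | 1,4-dioxaspiro[4.5]dec-6-en-8-one | O=C1C=CC2(CC1)OCCO2 | starting material
2 | 7-iodo-1,4-dioxaspiro[4.5]dec-6-en-8-one | O=C1C(I)=CC2(CC1)OCCO2 | intermediate
3 | 7-methyl-1,4-dioxaspiro[4.5]dec-6-en-8-one | O=C1C(C)=CC2(CC1)OCCO2 | intermediate
4 | 3-ethoxycyclopent-2-en-1-one | CCOC1=CC(=O)CC1 | starting material
5 | 3-ethenylcyclopent-2-en-1-one | C=CC1=CC(=O)CC1 | intermediate
6 | 2-(tert-butyldimethylsilyloxy)-4-ethenylcyclopenta-1,3-diene | C=CC1=CC(O[Si](C)(C)C(C)(C)C)=CC1 | intermediate
7 | 2,2,2-trifluoroethyl acrylate | C=CC(=O)OCC(F)(F)F | starting material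
8 | 2,2,2-trifluoroethyl 5-(tert-butyldimethylsilyloxy)-1-ethenylbicyclo[2.2.1]hept-5-ene-2-endo-carboxylate (enantiomer as in SMILES) | FC(F)(F)COC(=O)[C@@H]1C[C@H]2C[C@]1(C=C)C=C2O[Si](C)(C)C(C)(C)C | intermediate
9 | 2-[5-(tert-butyldimethylsilyloxy)-1-ethenylbicyclo[2.2.1]hept-5-en-2-endo-yl]propan-2-ol | CC(C)(O)[C@@H]1C[C@H]2C[C@]1(C=C)C=C2O[Si](C)(C)C(C)(C)C | intermediate
10 | tert-butyl{[4-ethenyl-5-endo-(prop-1-en-2-yl)bicyclo[2.2.1]hept-2-en-2-yl]oxy}dimethylsilane | CC(=C)[C@@H]1C[C@H]2C[C@]1(C=C)C=C2O[Si](C)(C)C(C)(C)C | intermediate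
11 | 3-exo-[8-(tert-butyldimethylsilyloxy)-7-methyl-1,4-dioxaspiro[4.5]dec-7-en-6-yl]-4-ethenyl-5-endo-(prop-1-en-2-yl)bicyclo[2.2.1]heptan-2-one (C9 and C10 as in SMILES) | CC(=C)[C@@H]1C[C@H]2C[C@]1(C=C)[C@H]([C@@H]3C4(OCCO4)CCC(O[Si](C)(C)C(C)(C)C)=C3C)C2=O | intermediate
12 | 3-exo-[8-(tert-butyldimethylsilyloxy)-7-methyl-1,4-dioxaspiro[4.5]dec-7-en-6-yl]-4-ethenyl-5-endo-(prop-1-en-2-yl)bicyclo[2.2.1]heptan-2-endo-ol | CC(=C)[C@@H]1C[C@H]2C[C@]1(C=C)[C@H]([C@@H]3C4(OCCO4)CCC(O[Si](C)(C)C(C)(C)C)=C3C)[C@H]2O | intermediate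
13 | tert-butyl{[6-(1-ethenyl-3-endo-methoxy-6-endo-(prop-1-en-2-yl)bicyclo[2.2.1]hept-2-exo-yl)-7-methyl-1,4-dioxaspiro[4.5]dec-7-en-8-yl]oxy}dimethylsilane | CC(=C)[C@@H]1C[C@H]2C[C@]1(C=C)[C@H]([C@@H]3C4(OCCO4)CCC(O[Si](C)(C)C(C)(C)C)=C3C)[C@H]2OC | intermediate
14 | 6-[1-ethenyl-3-endo-methoxy-6-endo-(prop-1-en-2-yl)bicyclo[2.2.1]hept-2-exo-yl]-7-methyl-7-(prop-2-en-1-yl)-1,4-dioxaspiro[4.5]decan-8-one (allyl trans, methyl cis to the bicycloheptyl group) | CC(=C)[C@@H]1C[C@H]2C[C@]1(C=C)[C@H]([C@@H]3C4(OCCO4)CCC(=O)[C@@]3(C)CC=C)[C@H]2OC | intermediate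
15 | 6-[1-ethenyl-3-endo-methoxy-6-endo-(prop-1-en-2-yl)bicyclo[2.2.1]hept-2-exo-yl]-7-methyl-7-[(E)-prop-1-en-1-yl]-1,4-dioxaspiro[4.5]decan-8-one | CC(=C)[C@@H]1C[C@H]2C[C@]1(C=C)[C@H]([C@@H]3C4(OCCO4)CCC(=O)[C@@]3(C)/C=C/C)[C@H]2OC | intermediate
16 | ring-B cyclohexene: tetracycle with C6=C7, C4 endo-isopropenyl, C1 endo-OMe, C8 methyl, C11 ethylene ketal, C14 ketone (rings A and B trans-fused) | CO[C@H]1[C@H]2C[C@@H](C(C)=C)[C@]3(C=C[C@@]4(C)[C@H]([C@H]13)C5(OCCO5)CCC4=O)C2 | intermediate (not isolated)
17 | saturated tetracyclic keto ketal: C1 endo-OMe, C4 endo-isopropyl, C8 methyl, C11 ethylene ketal, C14 ketone | CO[C@H]1[C@H]2C[C@@H](C(C)C)[C@]3(CC[C@@]4(C)[C@H]([C@H]13)C5(OCCO5)CCC4=O)C2 | intermediate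
18 | tetracyclic enol triflate: C13=C14–OSO2CF3, C11 ethylene ketal | CO[C@H]1[C@H]2C[C@@H](C(C)C)[C@]3(CC[C@@]4(C)[C@H]([C@H]13)C5(OCCO5)CC=C4OS(=O)(=O)C(F)(F)F)C2 | intermediate
19 | tetracyclic alkenyl bromide: C13=C14–Br, C11 ethylene ketal | CO[C@H]1[C@H]2C[C@@H](C(C)C)[C@]3(CC[C@@]4(C)[C@H]([C@H]13)C5(OCCO5)CC=C4Br)C2 | intermediate
20 | tetracyclic bromide: C14 equatorial Br (cis to the C8 methyl group), C11 ethylene ketal | CO[C@H]1[C@H]2C[C@@H](C(C)C)[C@]3(CC[C@@]4(C)[C@H]([C@H]13)C5(OCCO5)CC[C@@H]4Br)C2 | intermediate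
21 | tetracyclic bromo ketone: C11 ketone, C14 equatorial Br | CO[C@H]1[C@H]2C[C@@H](C(C)C)[C@]3(CC[C@@]4(C)[C@H]([C@H]13)C(=O)CC[C@@H]4Br)C2 | intermediate
22 | tetracyclic α-hydroxy ketone: C11 ketone, C12 axial OH, C14 equatorial Br | CO[C@H]1[C@H]2C[C@@H](C(C)C)[C@]3(CC[C@@]4(C)[C@H]([C@H]13)C(=O)[C@@H](O)C[C@@H]4Br)C2 | intermediate
23 | CNP0130529.1: C1 endo-OMe, C4 endo-isopropyl, C8 methyl, C11 axial OH and equatorial methyl, C12 axial OH, C14 equatorial Br | CO[C@H]1[C@H]2C[C@@H](C(C)C)[C@]3(CC[C@@]4(C)[C@H]([C@H]13)[C@](C)(O)[C@@H](O)C[C@@H]4Br)C2 | target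

**Totals.** Total step count: 19. Longest linear sequence: 17 steps (steps 3 to 19, from 4); steps 1 and 2 make the ring A enone 3.

**Steps most likely to fail**

1. Step 8. The open transition state may distinguish the two faces of enone 3 poorly, giving the C9 epimer, and addition at the hindered β-carbon next to the ketal may be so slow that loss of the silyl group from 10 competes. Fallback: the stereocontrol is moved from the substrate to a catalyst. The same partners 10 and 3 are combined under the chiral oxazaborolidinium Lewis acid of step 5, its enantiomer chosen to match the exo attack of 10, with Ph3PO as silyl-cation trap; this is a known catalyst-controlled Mukaiyama–Michael addition to cyclic enones. The enone face is then chosen by the Lewis acid bound to the C14 carbonyl and not by the open transition state. The fallback sets out from 10 and 3 and comes back at 11; it makes no new compound (F0).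

2. Step 13. Both alkenes sit on quaternary carbons, so loading of the ruthenium carbene may be slow and catalyst decay or alkene migration may win; the hydrogenation stage may also stall at the hindered C6=C7 bond. Fallback: the C6–C7 bond is closed by reductive carbonyl coupling instead. Ozonolysis of 15 (O3, CH2Cl2/MeOH, −78 °C; Me2S) should cleave all three alkenes to the keto dialdehyde 6-(6-endo-acetyl-1-formyl-3-endo-methoxybicyclo[2.2.1]hept-2-exo-yl)-7-methyl-8-oxo-1,4-dioxaspiro[4.5]decane-7-carbaldehyde F1. Intramolecular McMurry coupling of the two aldehydes (TiCl3(DME)1.5, Zn–Cu, DME, reflux, slow addition; aldehydes couple far faster than the two hindered ketones) should give the ring-B cyclohexene carrying an acetyl group at C4, F2. Lombardo methylenation of the methyl ketone (Zn, CH2Br2, TiCl4; not basic, so C4 is not epimerised) returns the route to 16, which is then hydrogenated over Pd/C to 17.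

3. Step 5. Diene 6 may scramble by [1,5]-hydrogen shift before it reacts, and the catalyst may give insufficient facial control with this hindered diene. Fallback: auxiliary control replaces catalyst control. Diene 6 is combined with (S)-3-acryloyl-4-benzyloxazolidin-2-one and Me2AlCl in CH2Cl2 at −78 °C (Evans auxiliary Diels–Alder reaction through the bidentate chelate; the auxiliary enantiomer is chosen on the same assumption as the catalyst). This should give the endo imide (S)-4-benzyl-3-{[5-(tert-butyldimethylsilyloxy)-1-ethenylbicyclo[2.2.1]hept-5-en-2-endo-yl]carbonyl}oxazolidin-2-one F3. Excess MeMgBr then converts the imide directly into carbinol 9 and releases the oxazolidinone. The fallback sets out from 6 and comes back at 9.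

**Further compounds**

F0 | step 8 | none | none
F1 | step 13 | 6-(6-endo-acetyl-1-formyl-3-endo-methoxybicyclo[2.2.1]hept-2-exo-yl)-7-methyl-8-oxo-1,4-dioxaspiro[4.5]decane-7-carbaldehyde | CC(=O)[C@@H]1C[C@H]2C[C@]1(C=O)[C@H]([C@@H]3C4(OCCO4)CCC(=O)[C@@]3(C)C=O)[C@H]2OC
F2 | step 13 | ring-B cyclohexene with C4 endo-acetyl (C6=C7, C11 ethylene ketal, C14 ketone) | CO[C@H]1[C@H]2C[C@@H](C(C)=O)[C@]3(C=C[C@@]4(C)[C@H]([C@H]13)C5(OCCO5)CCC4=O)C2
F3 | step 5 | (S)-4-benzyl-3-{[5-(tert-butyldimethylsilyloxy)-1-ethenylbicyclo[2.2.1]hept-5-en-2-endo-yl]carbonyl}oxazolidin-2-one | O=C([C@@H]1C[C@H]2C[C@]1(C=C)C=C2O[Si](C)(C)C(C)(C)C)N3[C@@H](Cc4ccccc4)COC3=O
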